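**Assumptions:**
- Gardenin D (5,3'-dihydroxy-6,7,8,4'-tetramethoxyflavone) has no stereocentres, so "single enantiomer" does not apply. The only stereo-element in the route is the E-alkene of the chalcone, which is consumed on cyclisation.
- Only bulk-catalogue starting materials are used (1, 2, 6), so the fully oxygenated acetophenone 5 is made rather than bought.

**Retrosynthetic overview**
1. The 5-OH and 3'-OH are unmasked last from the 5-OMe / 3'-OBn flavone 8 in one Lewis-acid step (peri-chelation-selective demethylation plus debenzylation).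
2. The pyranone C-ring is formed by oxidative cyclisation of 2'-hydroxychalcone 7 (O1–C2 bond).
3. Chalcone 7 comes from Claisen–Schmidt condensation of acetophenone 5 with O-benzylisovanillin 6 (the B-ring is bought intact).
4. The A-ring of 5 comes from 3,4,5-trimethoxyphenol by C-acetylation, then bromination and Cu-mediated methoxylation of the single remaining ring C–H.
5. Ring order: A and B rings are purchased aromatics; the C-ring is the only ring formed (step 5).

**Route**

**Step 1**
Reactants: 1, 3,4,5-trimethoxyphenol; 2, acetic acid (acyl donor and solvent)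
Product: 3, 1-(6-hydroxy-2,3,4-trimethoxyphenyl)ethanone (2'-hydroxy-4',5',6'-trimethoxyacetophenone)
Conditions: BF3·OEt2 (3 equiv), AcOH, 90 °C, 3 h; aqueous work-up
Reagents that add atoms: acetic acid (2), CC(=O)O
Why: BF3-promoted Friedel–Crafts C-acylation (via O-acetate/Fries) goes ortho to the phenol, since the two ortho positions are equivalent and para is blocked; the BF2 chelate of the product stops a second acylation.

**Step 2**
Reactants: 3
Product: 4, 1-(3-bromo-2-hydroxy-4,5,6-trimethoxyphenyl)ethanone
Conditions: NBS (1.05 equiv), MeCN, 0 °C → rt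
Reagents that add atoms: N-bromosuccinimide, O=C1CCC(=O)N1Br
Why: Electrophilic aromatic bromination at the only ring C–H, which is ortho to the phenol and an OMe; this is much faster than α-bromination of the ketone under non-acidic conditions.

**Step 3**
Reactants: 4
Product: 5, 1-(2-hydroxy-3,4,5,6-tetramethoxyphenyl)ethanone (2'-hydroxy-3',4',5',6'-tetramethoxyacetophenone)
Conditions: NaOMe (5 equiv, 25% in MeOH), CuBr (0.3 equiv), DMF, 110 °C, Ar; acidify on work-up
Reagents that add atoms: sodium methoxide, [Na+].[O-]C
Why: Ullmann-type Cu(I)-catalysed methoxylation of an o-bromophenoxide (the 5-bromovanillin → syringaldehyde reaction); the phenoxide deactivates the hindered ketone towards self-condensation.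

**Step 4**
Reactants: 5; 6, 3-(benzyloxy)-4-methoxybenzaldehyde (O-benzylisovanillin)
Product: 7, (E)-3-[3-(benzyloxy)-4-methoxyphenyl]-1-(2-hydroxy-3,4,5,6-tetramethoxyphenyl)prop-2-en-1-one
Conditions: KOH (50% aq., excess), EtOH, rt, 24–48 h; then dilute HCl
Reagents that add atoms: none (all product atoms come from 5 and 6)
Why: Claisen–Schmidt aldol condensation of the methyl ketone enolate with a non-enolisable aldehyde; E1cB dehydration gives the conjugated E-enone, and the benzyl and methyl ethers are base-stable.

**Step 5**
Reactants: 7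
Product: 8, 2-[3-(benzyloxy)-4-methoxyphenyl]-5,6,7,8-tetramethoxy-4H-chromen-4-one
Conditions: I2 (0.1 equiv), DMSO, 130 °C, 3 h; Na2S2O3 work-up
Reagents that add atoms: none
Why: I2/DMSO oxidative cyclisation of a 2'-hydroxychalcone (oxa-Michael closure then iodine-mediated dehydrogenation, with DMSO re-oxidising HI); only the 2'-OH can cyclise, so the flavone has the 5,6,7,8-tetramethoxy pattern.

**Step 6**
Reactants: 8
Product: 9, Gardenin D (5-hydroxy-2-(3-hydroxy-4-methoxyphenyl)-6,7,8-trimethoxy-4H-chromen-4-one)
Conditions: BCl3 (1 M in CH2Cl2, 5 equiv), pentamethylbenzene (3 equiv), CH2Cl2, −78 → 0 °C; MeOH, then aq. HCl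
Reagents that add atoms: none
Why: Lewis-acid ether cleavage: the benzyl ether cleaves at low temperature (the scavenger traps the benzyl cation), and only the 5-OMe, peri to C4=O, is activated through a six-membered boron chelate; the 6-, 7-, 8- and 4'-OMe groups are not cleaved at ≤0 °C.

**Compound list**
1 | 3,4,5-trimethoxyphenol | COc1cc(O)cc(OC)c1OC | starting material
2 | acetic acid | CC(=O)O | starting material
3 | 1-(6-hydroxy-2,3,4-trimethoxyphenyl)ethanone | CC(=O)c1c(O)cc(OC)c(OC)c1OC | intermediate
4 | 1-(3-bromo-2-hydroxy-4,5,6-trimethoxyphenyl)ethanone | CC(=O)c1c(O)c(Br)c(OC)c(OC)c1OC | intermediate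
5 | 1-(2-hydroxy-3,4,5,6-tetramethoxyphenyl)ethanone | CC(=O)c1c(O)c(OC)c(OC)c(OC)c1OC | intermediate
6 | 3-(benzyloxy)-4-methoxybenzaldehyde | COc1ccc(C=O)cc1OCc1ccccc1 | starting material
7 | (E)-3-[3-(benzyloxy)-4-methoxyphenyl]-1-(2-hydroxy-3,4,5,6-tetramethoxyphenyl)prop-2-en-1-one | COc1ccc(/C=C/C(=O)c2c(O)c(OC)c(OC)c(OC)c2OC)cc1OCc1ccccc1 | intermediate
8 | 2-[3-(benzyloxy)-4-methoxyphenyl]-5,6,7,8-tetramethoxy-4H-chromen-4-one | COc1ccc(-c2cc(=O)c3c(OC)c(OC)c(OC)c(OC)c3o2)cc1OCc1ccccc1 | intermediate
9 | Gardenin D | COc1ccc(-c2cc(=O)c3c(O)c(OC)c(OC)c(OC)c3o2)cc1O | target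

**Totals**
Total steps: 6. Longest linear sequence: 6 (from 1; aldehyde 6 is purchased).

**Three steps most likely to fail, with fallbacks**
1. **Step 3** (Cu-mediated methoxylation of a hindered, electron-rich aryl bromide; risk of protodebromination back to 3). Fallback: install the fourth oxygen before the acyl group. 1,2,3,4-Tetramethoxybenzene → Rieche formylation → Baeyer–Villiger/hydrolysis → 2,3,4,5-tetramethoxyphenol, then BF3/AcOH acetylation at its only free position gives 5 directly.
2. **Step 6** (one-pot BCl3 step; risk of over-demethylation at 6-OMe or 4'-OMe, or C-benzylation). Fallback: generate the 5-OH before ring formation. AlCl3 demethylation of 5 at the carbonyl-flanking 6'-OMe gives the symmetric 2',6'-dihydroxy-3',4',5'-trimethoxyacetophenone, which is carried through the flavone synthesis so the flavone already has a free 5-OH; the benzyl group is then removed by neutral hydrogenolysis (H2, Pd/C).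
3. **Step 5** (I2/DMSO cyclisation; risk of stalling at the flavanone, ring iodination or partial demethylation). Fallback: Baker–Venkataraman route, which also bypasses step 4. O-Acylate 5 with 3-benzyloxy-4-methoxybenzoyl chloride, rearrange with base (KOH/pyridine or LiHMDS) to the 1,3-diketone, and cyclodehydrate (H2SO4/AcOH) to 8.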